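## Retrosynthetic overview

- **Ring labels.** Ring A is the methoxy-bearing ring: C1 carries the CH2CH2 chain, C2 the biaryl bond, C3 an OH and C5 the OMe. Ring B is the 3-hydroxyphenyl ring. Ring C is the hydroquinone ring, joined through C1' to C2.
- **Last disconnection.** All four phenols are unmasked together from one tetrakis(methoxymethyl) ether.
- **Key disconnection.** Both C–C bonds on the C1/C2 edge of ring A are cut at once: C1–CH2 (ortho C–H alkylation) and C2–C1' (ipso arylation). One palladium/norbornene three-component reaction (Catellani reaction with Suzuki-Miyaura termination) makes both from an aryl iodide (ring A), a 2-arylethyl bromide (ring B) and an arylboronic acid (ring C).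
- **Enabling feature.** Ring A carries the contiguous triad C3(O)–C2(aryl)–C1(primary CH2). Iodine placed on C2 is flanked by the oxygen-bearing C3, so C1–H is the only ortho C–H bond. C1 is meta to both ring oxygens, so electrophilic substitution and ortho-lithiation cannot reach it, but palladium relayed from C2 through norbornene must land there.
- **Ring formation.** No ring of the target is built. Rings A, B and C are bought as 2-iodo-5-methoxyphenol, 3-(2-hydroxyethyl)phenol and hydroquinone. The only ring formed is a temporary five-membered palladacycle in the key step.

Key step: step 6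

Remark 1: the target SMILES carries no stereodescriptor, so the biaryl axis (ortho groups OH, OH, CH2) is taken as configurationally undefined and the route needs no stereocontrol.

Remark 2: the organopalladium species of step 6 are states of the catalyst present only in catalytic amount, so they are described in the Why line and carry no compound numbers.

## Route

Step 1
Reactants: 1 2-iodo-5-methoxyphenol
Product: 2 1-iodo-4-methoxy-2-(methoxymethoxy)benzene
Conditions: MOMCl, K2CO3, acetone, 0 °C → rt
Reagents that add atoms: chloromethyl methyl ether (MOMCl), COCCl
Why: Williamson-type O-alkylation of the phenoxide by the very reactive chloromethyl ether; the MOM ether is preferred to a benzyl ether because it offers no arene C–H bond for a competing intramolecular direct arylation at the arylpalladium stage of step 6.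

Step 2
Reactants: 3 3-(2-hydroxyethyl)phenol
Product: 4 3-(2-bromoethyl)phenol
Conditions: 48% aq HBr, 80 °C
Reagents that add atoms: hydrogen bromide, Br
Why: SN2 substitution of the protonated primary alcohol by bromide, in which the phenolic C–O bond is inert, so the two hydroxyl groups are told apart without a protecting group.

Step 3
Reactants: 4 3-(2-bromoethyl)phenol
Product: 5 1-(2-bromoethyl)-3-(methoxymethoxy)benzene
Conditions: MOMCl, K2CO3, acetone, 0 °C → rt
Reagents that add atoms: chloromethyl methyl ether (MOMCl), COCCl
Why: Williamson-type O-alkylation in which the phenoxide should react with MOMCl far faster, at or below room temperature, than it attacks the primary bromide or than carbonate causes E2 elimination, so the bromoethyl chain should survive.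

Step 4
Reactants: 6 hydroquinone
Product: 7 1,4-bis(methoxymethoxy)benzene
Conditions: NaH, MOMCl, THF/DMF, 0 °C → rt, N2
Reagents that add atoms: chloromethyl methyl ether (MOMCl), COCCl
Why: Double Williamson-type O-alkylation of the bis-phenoxide, run under nitrogen so that the electron-rich dianion is not oxidised to the quinone.

Step 5
Reactants: 7 1,4-bis(methoxymethoxy)benzene
Product: 10 [2,5-bis(methoxymethoxy)phenyl]boronic acid, via aryllithium 8 (not isolated), via lithium aryltriisopropoxyborate 9 (not isolated)
Conditions: n-BuLi, TMEDA, THF, −78 → 0 °C; B(OiPr)3, −78 °C → rt; sat. aq NH4Cl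
Reagents that add atoms: triisopropyl borate, CC(C)OB(OC(C)C)OC(C)C; water, O
Why: Directed ortho-metalation, in which the MOM oxygens bind lithium and all four ring C–H bonds of 7 are equivalent so only one aryllithium can form, followed by borate trapping and near-neutral hydrolysis that leaves the acetals intact.

Step 6
Reactants: 2 1-iodo-4-methoxy-2-(methoxymethoxy)benzene; 5 1-(2-bromoethyl)-3-(methoxymethoxy)benzene; 10 [2,5-bis(methoxymethoxy)phenyl]boronic acid
Product: 11 4-methoxy-2,2',5'-tris(methoxymethoxy)-6-{2-[3-(methoxymethoxy)phenyl]ethyl}-1,1'-biphenyl
Conditions: 2 (1 equiv), 5 (2 equiv), 10 (1.5 equiv), Pd(OAc)2 (5 mol %), tri(2-furyl)phosphine (12 mol %), norbornene (2 equiv), K2CO3 (4 equiv), DMF, 50 °C, argon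
Reagents that add atoms: none
Why: This is a Catellani reaction (palladium/norbornene cooperative catalysis) with Suzuki-Miyaura termination, a reaction type known for ortho-substituted aryl iodides, primary alkyl bromides and arylboronic acids: zerovalent palladium inserts into the C2–I bond of ring A, norbornene inserts syn on its exo face, and the resulting alkylpalladium, which has no syn β-hydrogen, palladates the neighbouring C1–H with carbonate assistance to give a five-membered palladacycle (Pd, two norbornyl carbons, C2, C1). The primary bromide 5 adds to this electron-rich divalent palladium centre in SN2 fashion to give tetravalent palladium, and reductive elimination joins the alkyl carbon to the aryl carbon, as is general for alkyl halides, forming the C1–CH2 bond. With both positions next to C2 now filled, steric strain drives β-carbon elimination, norbornene leaves unchanged, and the 2,6-disubstituted arylpalladium halide transmetalates with the boronate of 10 and reductively eliminates to form the C2–C1' biaryl bond and return zerovalent palladium. No ring of the product is closed (the palladacycle is a temporary ring, closed by C–H palladation and opened again by reductive elimination and β-carbon elimination) and no stereocentre is created. Site selectivity lies in the substrate: C3 carries OMOM, so C1–H is the only C–H bond next to C2, which excludes double alkylation and fixes the alkyl group on the carbon that is meta to both ring oxygens. Chemoselectivity (norbornene insertion before transmetalation, substitution of 5 before its dehydrobromination) should be secured by excess norbornene, a mild carbonate base, moderate temperature and the absence of free OH groups or benzyl-type arene C–H bonds near palladium.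

Step 7
Reactants: 11 4-methoxy-2,2',5'-tris(methoxymethoxy)-6-{2-[3-(methoxymethoxy)phenyl]ethyl}-1,1'-biphenyl
Product: 12 6-[2-(3-hydroxyphenyl)ethyl]-4-methoxy-[1,1'-biphenyl]-2,2',5'-triol (target)
Conditions: conc. HCl (cat.), degassed MeOH, 45 °C, argon
Reagents that add atoms: none
Why: Acid-catalysed acetal exchange (methanolysis) should remove all four MOM groups in one operation and carry the formaldehyde unit off as its dimethyl acetal, while the aryl methyl ether, the biaryl bond and the bibenzyl chain are inert to dilute acid.

## Compound list

| No. | Name | SMILES | Role |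
|---|---|---|---|
| 1 | 2-iodo-5-methoxyphenol | COc1ccc(I)c(O)c1 | starting material |
| 2 | 1-iodo-4-methoxy-2-(methoxymethoxy)benzene | COCOc1cc(OC)ccc1I | intermediate |
| 3 | 3-(2-hydroxyethyl)phenol | OCCc1cccc(O)c1 | starting material |
| 4 | 3-(2-bromoethyl)phenol | Oc1cccc(CCBr)c1 | intermediate |
| 5 | 1-(2-bromoethyl)-3-(methoxymethoxy)benzene | COCOc1cccc(CCBr)c1 | intermediate |
| 6 | hydroquinone (benzene-1,4-diol) | Oc1ccc(O)cc1 | starting material |
| 7 | 1,4-bis(methoxymethoxy)benzene | COCOc1ccc(OCOC)cc1 | intermediate |
| 8 | [2,5-bis(methoxymethoxy)phenyl]lithium | COCOc1ccc(OCOC)c([Li])c1 | intermediate |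
| 9 | lithium [2,5-bis(methoxymethoxy)phenyl]tri(propan-2-yloxy)borate | [Li+].COCOc1ccc(OCOC)c(c1)[B-](OC(C)C)(OC(C)C)OC(C)C | intermediate |
| 10 | [2,5-bis(methoxymethoxy)phenyl]boronic acid | COCOc1ccc(OCOC)c(B(O)O)c1 | intermediate |
| 11 | 4-methoxy-2,2',5'-tris(methoxymethoxy)-6-{2-[3-(methoxymethoxy)phenyl]ethyl}-1,1'-biphenyl | COCOc1cc(OC)cc(CCc2cccc(OCOC)c2)c1-c1cc(OCOC)ccc1OCOC | intermediate |
| 12 | 6-[2-(3-hydroxyphenyl)ethyl]-4-methoxy-[1,1'-biphenyl]-2,2',5'-triol | COc1cc(O)c(-c2cc(O)ccc2O)c(CCc2cccc(O)c2)c1 | target |

## Step count and risks

Total step count: 7.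
Longest linear sequence: 4 steps (6 → 7 → 10 → 11 → 12, or equally 3 → 4 → 5 → 11 → 12).

**Risk 1, step 6.**
- The first arylpalladium iodide may undergo Suzuki coupling before norbornene inserts.
- Carbonate may dehydrobrominate the 2-arylethyl bromide, and the resulting alkene may end the cycle by a Heck reaction.
- Transmetalation at the doubly flanked arylpalladium with an ortho-substituted boronic acid may be slow enough for protodeboronation or hydride termination to take over.

The fallback sets out from 5 and returns at 11. It makes the same C1–CH2 bond by carbomagnesiation of an aryne instead of by the palladium/norbornene relay. Bromide 5 is converted with Mg turnings in THF into {2-[3-(methoxymethoxy)phenyl]ethyl}magnesium bromide F1. Commercial 3-fluoro-5-methoxyphenol (COc1cc(O)cc(F)c1) is protected (MOMCl, K2CO3, acetone) as 1-fluoro-3-methoxy-5-(methoxymethoxy)benzene F2. n-BuLi in THF at −78 °C should lithiate F2 between fluorine and the MOM ether to give [2-fluoro-4-methoxy-6-(methoxymethoxy)phenyl]lithium F3. After addition of F1 and warming, loss of LiF gives 5-methoxy-3-(methoxymethoxy)benzyne F4. F1 adds to F4 at the aryne carbon remote from the OMOM group, the usual regiochemistry of 3-alkoxyarynes, to give {4-methoxy-2-(methoxymethoxy)-6-{2-[3-(methoxymethoxy)phenyl]ethyl}phenyl}magnesium bromide F5. An I2 quench then gives 2-iodo-5-methoxy-1-(methoxymethoxy)-3-{2-[3-(methoxymethoxy)phenyl]ethyl}benzene F6. A separate Suzuki-Miyaura coupling of F6 with 10 (Pd(OAc)2, 2-dicyclohexylphosphino-2',6'-dimethoxybiphenyl, K3PO4, toluene/H2O, 90 °C) gives 11.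

**Risk 2, step 5.**
- Lithiation may be incomplete or go twice.
- A MOM group may be lost if the work-up turns acidic.
- The electron-rich ortho-alkoxy boronic acid may protodeboronate on isolation or storage.

The fallback sets out from 7 and returns at 11. It replaces the carbanion route by halogenation and palladium-catalysed borylation. Electrophilic bromination (NBS, MeCN, 0 °C) gives 2-bromo-1,4-bis(methoxymethoxy)benzene F7. Miyaura borylation (bis(pinacolato)diboron, PdCl2(dppf), KOAc, dioxane, 85 °C) then gives 2-[2,5-bis(methoxymethoxy)phenyl]-4,4,5,5-tetramethyl-1,3,2-dioxaborolane F8. This neutral ester can be purified by chromatography and takes the place of 10 in step 6 to give 11.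

**Risk 3, step 7.**
- The released formaldehyde unit may be recaptured by the electron-rich positions C4 and C6 of ring A.
- It may also bridge the two phenols that flank the biaryl axis as a methylene acetal.
- Ring C may be oxidised by air during purification of the free tetraphenol.

The fallback sets out from 11 and returns at 12. It changes both the fate of the C1 unit and the way the product is purified. The MOM groups are cleaved in aprotic medium with ZnBr2 and propane-1-thiol (CH2Cl2, 0 °C → rt), so the formaldehyde unit is trapped irreversibly as a dithioacetal. The crude phenol is acetylated in the same flask (Ac2O, pyridine) to the air-stable 6-[2-(3-acetoxyphenyl)ethyl]-4-methoxy-[1,1'-biphenyl]-2,2',5'-triyl triacetate F9. F9 is purified and then released by acid-catalysed methanolysis (cat. HCl, degassed MeOH, argon) to give 12.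

## Further compounds

F1 | step 6 | {2-[3-(methoxymethoxy)phenyl]ethyl}magnesium bromide | COCOc1cccc(CC[Mg]Br)c1
F2 | step 6 | 1-fluoro-3-methoxy-5-(methoxymethoxy)benzene | COCOc1cc(F)cc(OC)c1
F3 | step 6 | [2-fluoro-4-methoxy-6-(methoxymethoxy)phenyl]lithium | COCOc1cc(OC)cc(F)c1[Li]
F4 | step 6 | 5-methoxy-3-(methoxymethoxy)benzyne | COCOC1=CC(OC)=CC#C1
F5 | step 6 | {4-methoxy-2-(methoxymethoxy)-6-{2-[3-(methoxymethoxy)phenyl]ethyl}phenyl}magnesium bromide | COCOc1cc(OC)cc(CCc2cccc(OCOC)c2)c1[Mg]Br
F6 | step 6 | 2-iodo-5-methoxy-1-(methoxymethoxy)-3-{2-[3-(methoxymethoxy)phenyl]ethyl}benzene | COCOc1cc(OC)cc(CCc2cccc(OCOC)c2)c1I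
F7 | step 5 | 2-bromo-1,4-bis(methoxymethoxy)benzene | COCOc1ccc(OCOC)c(Br)c1
F8 | step 5 | 2-[2,5-bis(methoxymethoxy)phenyl]-4,4,5,5-tetramethyl-1,3,2-dioxaborolane | COCOc1ccc(OCOC)c(B2OC(C)(C)C(C)(C)O2)c1
F9 | step 7 | 6-[2-(3-acetoxyphenyl)ethyl]-4-methoxy-[1,1'-biphenyl]-2,2',5'-triyl triacetate | COc1cc(OC(C)=O)c(-c2cc(OC(C)=O)ccc2OC(C)=O)c(CCc2cccc(OC(C)=O)c2)c1
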